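**Retrosynthetic overview**

- Target 11 comes from N-detosylation of 10, and 10 from hydrodediazoniation of amine 8 (C5–NH2 becomes C5–H).
- Amine 8 comes from 5-amino-1-tosylindole 5 by one NBS operation that forms the C3–Br, C4–Br and C6–Br bonds.
- Amine 5 comes from 5-nitroindole 1 by N-tosylation and nitro reduction.
- Feature used: in the benzo ring C4 and C6 flank C5, so an NH2 on C5 is ortho to both, and its para carbon is the ring-fusion atom C7a. C3 is the β-carbon of the pyrrole ring. The C5–H of the target is where the director is erased.
- No ring is formed: the indole bicycle (pyrrole ring fused to the benzo ring) is bought intact in 1.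

Key step: step 3

Remark on the chemistry: the three brominations of step 3 are assumed to run in the order C4, C6, C3, and intermediates 6 and 7 are numbered on that basis. Tosyl means p-tolylsulfonyl on N1.

**Route**

Step 1
Reactants: 1 5-nitroindole; 2 p-toluenesulfonyl chloride
Product: 4 5-nitro-1-tosylindole, via sodium 5-nitroindol-1-ide 3 (not isolated)
Conditions: NaH (1.2 equiv), DMF, 0 °C; then TsCl (1.1 equiv), 0 °C to rt
Reagents that add atoms: p-toluenesulfonyl chloride (compound 2), Cc1ccc(cc1)S(Cl)(=O)=O
Why: NaH deprotonates the indole N–H, which the 5-nitro group makes more acidic, and the sodium indolide attacks the sulfonyl chloride at sulfur (N-sulfonylation).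

Step 2
Reactants: 4 5-nitro-1-tosylindole
Product: 5 5-amino-1-tosylindole
Conditions: Fe powder, NH4Cl, EtOH/H2O (4:1), 80 °C
Reagents that add atoms: none
Why: Béchamp-type reduction by Fe in buffered aqueous ethanol should take the nitro group to the amine by stepwise electron and proton transfer, leaving the N-sulfonyl group and the C2=C3 bond untouched.

Step 3
Reactants: 5 5-amino-1-tosylindole
Product: 8 5-amino-3,4,6-tribromo-1-tosylindole, via 5-amino-4-bromo-1-tosylindole 6 (not isolated), via 5-amino-4,6-dibromo-1-tosylindole 7 (not isolated)
Conditions: NBS (3.05 equiv, portionwise), DMF, −10 °C to rt, dark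
Reagents that add atoms: N-bromosuccinimide, O=C1CCC(=O)N1Br
Why: NBS delivers electrophilic bromine in three successive electrophilic aromatic substitutions (Wheland intermediate, then proton loss); the first two occur ortho to the C5 amino group, at C4 and then C6, and the third at C3, where the cation is stabilised by the N1 lone pair although the sulfonyl group attenuates it. The closest known reactions are the ortho,ortho-dibromination of para-blocked anilines with NBS in DMF and the C3 bromination of N-sulfonylindoles. No ring is closed and no stereocentre is formed; three C–Br bonds are made. The step needs site selectivity among C2, C3, C4, C6 and C7: the amino group activates only its ortho carbons because its para carbon is the ring-fusion atom C7a, C7 is meta to it and stays unactivated, and C3 is preferred over C2 by the innate β-reactivity of the indole. The tosyl group tempers the pyrrole ring so that the amino-directed brominations run first and protects the electron-rich aminoindole from oxidation, while exact stoichiometry, portionwise addition and low temperature should hold back a fourth bromination at C2 or C7.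

Step 4
Reactants: 8 5-amino-3,4,6-tribromo-1-tosylindole
Product: 10 3,4,6-tribromo-1-tosylindole, via 3,4,6-tribromo-1-tosylindole-5-diazonium hydrogen sulfate 9 (not isolated)
Conditions: NaNO2, conc. H2SO4, AcOH, 0–5 °C; then 50% aq H3PO2, 0 °C to rt
Reagents that add atoms: none
Why: Nitrosylsulfuric acid formed from NaNO2 and H2SO4 diazotizes the weakly basic 2,6-dibromoaniline unit, and H3PO2 reduces the diazonium salt by a radical chain in which the aryl radical takes hydrogen from P–H (hydrodediazoniation); the N1 sulfonyl group blocks N-nitrosation and the halide-free acid avoids displacement of an ortho bromine.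

Step 5
Reactants: 10 3,4,6-tribromo-1-tosylindole
Product: 11 3,4,6-tribromoindole
Conditions: Cs2CO3 (3 equiv), THF/MeOH (2:1), rt
Reagents that add atoms: none
Why: Methoxide formed from Cs2CO3 and methanol attacks the sulfonyl sulfur and expels the indolide, a good leaving group because three bromines stabilise it (nucleophilic N-desulfonylation), and the aryl C–Br bonds should be inert to this mild base.

**Compound list**

1 | 5-nitroindole | [O-][N+](=O)c1ccc2[nH]ccc2c1 | starting material
2 | p-toluenesulfonyl chloride | Cc1ccc(cc1)S(Cl)(=O)=O | starting material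
3 | sodium 5-nitroindol-1-ide | [Na+].[O-][N+](=O)c1ccc2[n-]ccc2c1 | intermediate (not isolated)
4 | 5-nitro-1-tosylindole | Cc1ccc(cc1)S(=O)(=O)n1ccc2cc(ccc21)[N+]([O-])=O | intermediate
5 | 5-amino-1-tosylindole | Cc1ccc(cc1)S(=O)(=O)n1ccc2cc(N)ccc21 | intermediate
6 | 5-amino-4-bromo-1-tosylindole | Cc1ccc(cc1)S(=O)(=O)n1ccc2c(Br)c(N)ccc21 | intermediate (not isolated)
7 | 5-amino-4,6-dibromo-1-tosylindole | Cc1ccc(cc1)S(=O)(=O)n1ccc2c(Br)c(N)c(Br)cc21 | intermediate (not isolated)
8 | 5-amino-3,4,6-tribromo-1-tosylindole | Cc1ccc(cc1)S(=O)(=O)n1cc(Br)c2c(Br)c(N)c(Br)cc21 | intermediate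
9 | 3,4,6-tribromo-1-tosylindole-5-diazonium hydrogen sulfate | Cc1ccc(cc1)S(=O)(=O)n1cc(Br)c2c(Br)c([N+]#N)c(Br)cc21.OS(=O)(=O)[O-] | intermediate (not isolated)
10 | 3,4,6-tribromo-1-tosylindole | Cc1ccc(cc1)S(=O)(=O)n1cc(Br)c2c(Br)cc(Br)cc21 | intermediate
11 | 3,4,6-tribromoindole | Brc1cc(Br)c2c(Br)c[nH]c2c1 | target

**Step count**

Total steps: 5. Longest linear sequence: 5 steps, from 5-nitroindole 1.

**Steps most likely to fail**

Step 3. The third bromination may stall, because the sulfonyl group and the neighbouring C4 bromine deactivate and crowd C3. The remaining NBS could then oxidise or N-brominate the amine, or brominate C2 or C7. Fallback, setting out from 1 and coming back at 8: the C3 bromine is placed first, on the free indole, where the pyrrole ring is not deactivated.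
- 5-Nitroindole 1 with NBS (1.0 equiv) in DMF at 0 °C should give 3-bromo-5-nitroindole F1.
- NaH in DMF converts F1 into sodium 3-bromo-5-nitroindol-1-ide F2, which is not isolated, and tosyl chloride 2 then gives 3-bromo-5-nitro-1-tosylindole F3.
- Fe powder and NH4Cl in aqueous ethanol reduce the nitro group without touching the C–Br bond, giving 5-amino-3-bromo-1-tosylindole F4.
- NBS (2.0 equiv) in DMF at −10 °C then performs only the two amino-directed ortho brominations. The monobrominated intermediate is assumed to be 5-amino-3,4-dibromo-1-tosylindole F5 (not isolated), and the product is 8.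

Step 4. Diazotization of the hindered, weakly basic and poorly soluble amine may be incomplete in the acid medium, and water may capture the diazonium ion before it is reduced. Fallback, setting out from 8 and coming back at 10: the diazonium salt is made without water and isolated, then reduced in a separate electron-transfer step.
- NOBF4 in MeCN at −30 to 0 °C, followed by precipitation with diethyl ether, should give 3,4,6-tribromo-1-tosylindole-5-diazonium tetrafluoroborate F6.
- Catalytic FeSO4 in DMF at rt (divalent iron starts the radical chain, DMF is the hydrogen donor) then gives 10.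

Step 5. The sulfonyl cleavage may be slow, and the 3-bromoindole may degrade meanwhile by loss of the C3 bromine or by N-methylation from the sulfonate ester formed. Fallback, setting out from 5 and coming back at 11: the C3 bromine is introduced only after the tosyl group is gone.
- Amine 5 with NBS (2.0 equiv) in DMF at −10 °C is stopped at the dibromide 7, formed via 6, and 7 is isolated.
- NaNO2/H2SO4/AcOH and then H3PO2, as in step 4, pass through 4,6-dibromo-1-tosylindole-5-diazonium hydrogen sulfate F7 (not isolated) and give 4,6-dibromo-1-tosylindole F8.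
- Cs2CO3 in THF/MeOH removes the tosyl group to give 4,6-dibromoindole F9.
- NBS (1.0 equiv) in DMF at 0 °C brominates the free indole at C3 and gives 11.

**Further compounds**

F1 | step 3 | 3-bromo-5-nitroindole | [O-][N+](=O)c1ccc2[nH]cc(Br)c2c1
F2 | step 3 | sodium 3-bromo-5-nitroindol-1-ide | [Na+].[O-][N+](=O)c1ccc2[n-]cc(Br)c2c1
F3 | step 3 | 3-bromo-5-nitro-1-tosylindole | Cc1ccc(cc1)S(=O)(=O)n1cc(Br)c2cc(ccc21)[N+]([O-])=O
F4 | step 3 | 5-amino-3-bromo-1-tosylindole | Cc1ccc(cc1)S(=O)(=O)n1cc(Br)c2cc(N)ccc21
F5 | step 3 | 5-amino-3,4-dibromo-1-tosylindole | Cc1ccc(cc1)S(=O)(=O)n1cc(Br)c2c(Br)c(N)ccc21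
F6 | step 4 | 3,4,6-tribromo-1-tosylindole-5-diazonium tetrafluoroborate | Cc1ccc(cc1)S(=O)(=O)n1cc(Br)c2c(Br)c([N+]#N)c(Br)cc21.F[B-](F)(F)F
F7 | step 5 | 4,6-dibromo-1-tosylindole-5-diazonium hydrogen sulfate | Cc1ccc(cc1)S(=O)(=O)n1ccc2c(Br)c([N+]#N)c(Br)cc21.OS(=O)(=O)[O-]
F8 | step 5 | 4,6-dibromo-1-tosylindole | Cc1ccc(cc1)S(=O)(=O)n1ccc2c(Br)cc(Br)cc21
F9 | step 5 | 4,6-dibromoindole | Brc1cc(Br)c2cc[nH]c2c1
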